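## Structural features

Skeleton locants used throughout: the seven-membered ring is C1–C5 plus C6 and C10 (exocyclic methylene on C1, gem-dimethyl on C5), the cyclopentane is C6–C10, and quaternary C9 (methyl) is joined by the single bond C9–C11 to a 2,7-dioxabicyclo[3.2.1]octan-3-one. That bicycle consists of the lactone O13–C14–C15–C16–C11–C12 and the tetrahydrofuran O18–C17–C16–C11–C12, which share C11, C12 and C16; C19 is the ester carbonyl on C17. The eight stereocenters are 6R, 9R, 10S, 11R, 12S, 15S, 16R, 17R in these locants, and C10, C9, C11 and C12/C16 are contiguous across the inter-ring bond. H6 and H10 are cis; the C9 methyl lies on the face of C1 and C5, and C11 on the face of the ring-fusion hydrogens. In the bicycle the hydroazulenyl group on C11 sits over the lactone bridge, the C15 acetoxy group is equatorial and the C17 ester is exo; opened up, C15–C16–C17 is an internally mirror-symmetric triad with both oxygens trans to C11. Fragile groups are the acylal carbon C12, the α-acetoxy lactone, the α-alkoxy ester at C17, the 1,1-disubstituted alkene (it would not survive ozone and can migrate under acid) and C10 once C1 is a ketone. The real difficulty is quaternary C9, flanked by the stereogenic C10 and C11, and the stereocontrolled link between two hindered halves. The key step uses the fact that C9 carries a methyl group, the ring carbon C8 and the exocyclic one-carbon unit C11: with C8 oxidised this is a 2-formyl-2-methylcyclopentanone, the product of a 1,2-acyl shift in a 3-methyl-2,3-epoxycyclohexanone in which C11 is still a ring atom.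

## Logic of the disconnections

35 is traced to 34 and then 33 by cutting the C1=CH2 bond back to a C1 carbonyl kept as a dioxolane. The alkene cannot pass the two ozonolyses of the route, so it is made last. The demand is a methylenation that leaves the acylal, acetate and ester alone and does not epimerise C10.

33 is traced to 32 (acetate off) and 32 to 31/30 by cutting C12–O18 and O13–C14. This removes both heterocycles and the C12 stereocenter and exposes an open aldehyde with two identical hydroxy ester arms on C16. The forward closure must choose the right arm; C11 makes that choice, because only one mode keeps the hydroazulenyl group away from the exo ester.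

30 is traced to 29 by changing the C12 aldehyde into a nitromethyl group, and 29 via 28 to 25 by rejoining the carboxyl carbons C14 and C19 as a ring alkene. The acyclic triad thus becomes a cis-cyclopent-4-ene-1,3-diol that carries the C11 substituent on C16 trans to both oxygens. The forward steps (ozonolysis, oxidation, esterification, oxidative Nef reaction) must not touch C11.

24 is traced to 20 and 21 by cutting the C15–O and C17–O bonds (both oxygens come from one molecule of dioxygen) and the C11–C16 bond. Three stereocenters disappear and the whole oxygenated triad becomes a cyclopentadienyl unit. A hydride reduction of a 2-substituted cyclopentene-1,3-dione would deliver hydrogen anti to the C11 substituent and give the all-cis diol, the wrong triad; cycloaddition of singlet oxygen anti to that substituent gives the required trans,trans arrangement directly. The demands are face selectivity at C11 under control of C9 and capture of the kinetic 5-substituted diene before its hydrogen shift.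

20 is traced to 17 by cutting C11=C12 (nitroaldol condensation), and 17 through 15 and 13 to 12 by reinstating the C8 carbonyl. The C8 oxygen is removed early, on a molecule that holds only a ketal and a vinyl group, with the aldehyde parked as that vinyl group.

12 is traced to 11 by breaking C8–C9 and re-forming C8–C11. The cyclopentanone becomes a cyclohexanone oxide and the quaternary stereocenter C9 becomes an epoxide carbon whose face decides its configuration. The forward step needs acyl migration with inversion at C9 and a single epoxide diastereomer.

11 is traced to 10 (epoxide to enone), 10 to 9 (ketal to ketone) and 9 to 8 (enone to silyl enol ether). The demands are convex-face epoxidation, ketalisation of C1 only, and regiospecific dehydrogenation on the C11/C9 side.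

8 is traced to 5 and 7 by cutting C6–C7 and C9–C10 (Diels–Alder). The gain is the whole carbon framework with the cis relationship of C6 and C10; the catalyst must set their absolute configuration on a dienophile hindered by the neighbouring gem-dimethyl group.

5 is traced through 3 and 2 to 1 by removing the inserted ring carbon and the conjugate-added methyl group, and 7 to 6. This sequence fixes the position of the gem-dimethyl group relative to the enone beyond doubt.

## Other disconnections considered

Alternative 1: The cut is in the seven-membered ring, at C2–C3 and C5–C6. Forward, a dirhodium carbenoid (Rh2(OAc)4 or a chiral analogue such as Rh2(R-DOSP)4) from the vinyldiazoacetate A1 cyclopropanates the terminal alkene of the ethoxydiene A2, and the cis-divinylcyclopropane undergoes Cope rearrangement to the cycloheptadiene A3.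
- In favour: the ring, the gem-dimethyl carbon and the C1 oxygen arrive in one convergent operation, and the quaternary C9 is already in the cyclopentene.
- Against: C9 must first be made as a single enantiomer. C6 is then set relative to C9 only by the difference between a methyl group and a silyloxyethyl chain. The vinyl terminus C5 carries two methyl groups, one of which must point into the boat transition state, so the Cope step should be slow or diverted. A3 has an ester on C3 that the target lacks. C11 is still a methylene, so the C11–C16 bond and the C11 stereocenter would have to be made later from a neopentyl nucleophile.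
- Comparison: in steps to the carbocycle and in convergence this alternative is the better. In stereocontrol the chosen plan is stronger, since C6 and C10 come from one catalytic cycloaddition and C9 follows from them stereospecifically. Both key steps are concerted rearrangements, but the ring contraction has a close precedent on the same ring type.

Alternative 2: The cut is at C12–O18 and O13–C14. Forward, acid converts the open aldehyde A4 into the lactol with the C17 hydroxyl, and the lactol oxygen is acylated by the C14 ester, giving the bicycle A5.
- In favour: two rings and the C12 stereocenter form in one thermodynamically driven step, and five stereocenters are reduced to C11 plus a symmetric triad. This closure is the equal of any other way to finish the bicycle, and the chosen route ends with it (step 19).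
- Against, as the centre of the strategy: it says nothing about C9 or the hydroazulene. Its selectivity rests on a conformational preference, not on a stereospecific mechanism. Lactonisation between the two arms can compete, and C11 is α to the aldehyde.
- Comparison: in structure built per step it is the better (two rings against one). In mechanistic certainty the acyl shift is the better. In step economy the two are equal, because both belong to the same route.

Alternative 3: The cut is at C16–C17 and C15–O. Forward, heating the alkoxyamine A6 gives the C17 radical, which closes 5-exo onto C16 of the unsaturated lactone; the C15 radical recombines with the aminoxyl to give A7.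
- In favour: one step forms the tetrahydrofuran and sets C15, C16 and C17 in a rigid transition state. No symmetric diol and no late ozonolysis are needed, so the exocyclic methylene can be present throughout. In late-stage economy this is the better of the two end-games.
- Against: C11 and the C12 acetal must already be in place. The N–O bond has to be cleaved before acetylation. The thermolysis heats an acylal, and reversible C–O homolysis can erode C15.
- Comparison: it addresses the bicycle only, so on structure it complements the ring contraction and does not replace it. On mechanism the radical closure is as predictable as the ionic shift in ring size and fusion, and less so at C17.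

Key step: step 9

Remarks on the chemistry:
- The cycloheptenone 5 is made by siloxycyclopropane ring expansion and not by diazoalkane homologation of 4,4-dimethylcyclohexenone, because insertion next to an enone can take the vinyl or the alkyl side and would leave the position of the gem-dimethyl group uncertain.
- The sense of induction in step 5 is assigned from the usual α-C–H···O binding model of the oxazaborolidinium catalyst and is an assumption; if it is the reverse, the (R)-catalyst is used.
- The structures of 11 and 12 need no correction: inversion at C9 during the shift turns the convex-face epoxide into the C9 configuration of the target.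

## Route

Step 1
Reactants: 1 3-methylcyclohex-2-en-1-one
Product: 2 3,3-dimethyl-1-(trimethylsilyloxy)cyclohex-1-ene
Conditions: MeMgBr, CuBr·SMe2 (5 mol %), TMSCl, HMPA, THF, −78 °C; Et3N
Reagents that add atoms: methylmagnesium bromide, C[Mg]Br; chlorotrimethylsilane, C[Si](C)(C)Cl
Why: Copper-catalysed conjugate addition to the β-methyl enone, accelerated and trapped by TMSCl, should give the silyl enol ether regiospecifically on the side of the new quaternary carbon.

Step 2
Reactants: 2 3,3-dimethyl-1-(trimethylsilyloxy)cyclohex-1-ene
Product: 3 5,5-dimethyl-1-(trimethylsilyloxy)bicyclo[4.1.0]heptane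
Conditions: Et2Zn, CH2I2, CH2Cl2, 0 °C → rt
Reagents that add atoms: diiodomethane, ICI
Why: Simmons–Smith cyclopropanation (Furukawa variant) of an electron-rich enol ether; the product is racemic and its stereocenters are lost in step 3.

Step 3
Reactants: 3 5,5-dimethyl-1-(trimethylsilyloxy)bicyclo[4.1.0]heptane
Product: 5 4,4-dimethylcyclohept-2-en-1-one, via 3-chloro-4,4-dimethylcycloheptan-1-one 4 (not isolated)
Conditions: FeCl3, DMF, 0 °C → rt; then NaOAc, MeOH, reflux
Reagents that add atoms: none
Why: Ito–Saegusa ring expansion: FeCl3 oxidises the siloxycyclopropane, the internal bond cleaves to the β-keto radical, which is chlorinated, and NaOAc eliminates HCl. The inserted carbon becomes the enone α-carbon, so the gem-dimethyl group ends at C4 of the cycloheptenone.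

Step 4
Reactants: 6 (E)-pent-3-en-2-one
Product: 7 (E)-2-(tert-butyldimethylsilyloxy)penta-1,3-diene
Conditions: TBSOTf, Et3N, Et2O, 0 °C
Reagents that add atoms: tert-butyldimethylsilyl trifluoromethanesulfonate, CC(C)(C)[Si](C)(C)OS(=O)(=O)C(F)(F)F
Why: Soft enolisation at the methyl group (kinetic α′ deprotonation) should give the cross-conjugated 2-silyloxydiene with the E alkene unchanged.

Step 5
Reactants: 5 4,4-dimethylcyclohept-2-en-1-one; 7 (E)-2-(tert-butyldimethylsilyloxy)penta-1,3-diene
Product: 8 cis-fused Diels–Alder adduct (C1 ketone, C8 silyl enol ether with C8=C11, C9 methyl)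
Conditions: (S)-o-tolyl-CBS oxazaborolidine (20 mol %), AlBr3 (16 mol %), CH2Cl2, −78 → −40 °C
Reagents that add atoms: none
Why: Catalytic asymmetric Diels–Alder reaction of a cyclic enone with a 2-silyloxydiene: the nucleophilic CH2 terminus (C7) bonds to the β-carbon C6 and the methyl-bearing terminus (C9) to C10, so both diene substituents direct the same regiochemistry. Suprafacial addition makes H6 and H10 cis, and the catalyst, bound to the C1 carbonyl, blocks one face of the enone and so sets the absolute configuration of C6 and C10; the endo C9 center is removed in step 6.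

Step 6
Reactants: 8 cis-fused Diels–Alder adduct
Product: 9 cis-fused enedione (C1 ketone, C8 enone with C11=C9)
Conditions: Pd(OAc)2 (10 mol %), O2 (1 atm), DMSO, rt
Reagents that add atoms: none
Why: Saegusa–Ito oxidation: the divalent palladium enolate forms at C11 and β-hydride elimination from C9 places the double bond regiospecifically at C11=C9. C6 and C10 are untouched under these neutral conditions.

Step 7
Reactants: 9 cis-fused enedione
Product: 10 enone ketal (C1 dioxolane)
Conditions: TMSOCH2CH2OTMS, TMSOTf (5 mol %), CH2Cl2, −78 → −20 °C; pyridine
Reagents that add atoms: 1,2-bis(trimethylsilyloxy)ethane, C[Si](C)(C)OCCO[Si](C)(C)C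
Why: Noyori ketalisation: the saturated C1 ketone should react well before the β,β-disubstituted enone, and the aprotic low-temperature conditions avoid enolisation towards C10, which is α to C1 and γ to C8.

Step 8
Reactants: 10 enone ketal
Product: 11 epoxy ketone (C9–C11 epoxide on the face of H6 and H10)
Conditions: 30% H2O2, NaOH (cat.), MeOH, 0 → 15 °C
Reagents that add atoms: hydrogen peroxide, OO
Why: Weitz–Scheffer epoxidation, as for isophorone: hydroperoxide adds to C9 from the convex face, anti to the pseudoaxial C10–C1 bond of the cis-fused bicycle, and the enolate closes the ring, so the oxygen ends syn to H6 and H10 and the methyl syn to C1.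

Step 9
Reactants: 11 epoxy ketone
Product: 12 hydroazulenone carbaldehyde (C8 ketone, C9 methyl and formyl, C1 dioxolane)
Conditions: BF3·OEt2 (1.2 equiv), CH2Cl2, −40 → 0 °C, 30 min; cold aqueous NaHCO3
Reagents that add atoms: none
Why: BF3 coordinates the epoxide oxygen and the C9–O bond lengthens, since C9 is tertiary and remote from the carbonyl; the C8–C11 bond, which lies on the side of C9 opposite the departing oxygen, shifts to C9 while C11–O becomes the aldehyde carbonyl (Lewis-acid epoxy ketone rearrangement, a semipinacol 1,2-acyl shift). The closest known case is the BF3-mediated conversion of isophorone oxide into 2-formyl-2,4,4-trimethylcyclopentanone. The cyclopentanone ring C6–C7–C8–C9–C10 is closed by this 1,2-migration, that is by contraction of the cyclohexanone, and not by an end-to-end cyclisation. The new stereocenter C9 is controlled by the epoxide face: the acyl carbon enters anti to the leaving oxygen, C9 is inverted, the methyl group stays syn to C1 and C11 ends on the face of H6 and H10. Because bond breaking and migration are concerted, no free cation is available to scramble C9 or to lose the C10 proton. The step needs acyl in preference to hydride migration (a hydride shift would give the 1,2-dione), which is the normal course for β,β-disubstituted epoxy ketones. It also needs a single epoxide diastereomer, secured in step 8, and survival of the dioxolane, which low temperature, short contact and a cold basic quench should secure. The β-keto aldehyde is deformylated by aqueous base and is therefore used at once.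

Step 10
Reactants: 12 hydroazulenone carbaldehyde
Product: 13 C9 vinyl ketone
Conditions: Ph3PCH3Br, NaN(SiMe3)2, THF, 0 °C; then 12, −78 → 0 °C
Reagents that add atoms: methyltriphenylphosphonium bromide, C[P+](c1ccccc1)(c1ccccc1)c1ccccc1.[Br-]
Why: Wittig methylenation: the aldehyde should react far faster than the neopentyl ketone, and in the absence of oxygen nucleophiles no retro-Claisen deformylation can occur. The vinyl group masks C11 for the next step.

Step 11
Reactants: 13 C9 vinyl ketone
Product: 15 C9 vinyl hydroazulene ketal (C8 methylene), via C8 hydrazone 14 (not isolated)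
Conditions: N2H4·H2O, diethylene glycol, 130 °C; then KOH, 200 °C, argon
Reagents that add atoms: none
Why: Wolff–Kishner reduction (Huang–Minlon procedure), which works on ketones flanked by a quaternary carbon such as camphor. The dioxolane and the vinyl group, which has no allylic hydrogen, are inert to the base, and no stereocenter is epimerisable.

Step 12
Reactants: 15 C9 vinyl hydroazulene ketal
Product: 17 C9 carbaldehyde (C8 methylene), via secondary ozonide 16 (not isolated)
Conditions: O3, CH2Cl2/MeOH, −78 °C; Me2S, −78 °C → rt
Reagents that add atoms: ozone, [O-][O+]=O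
Why: Ozonolysis of the only alkene with reductive work-up returns the C11 aldehyde, now without the C8 oxygen.

Step 13
Reactants: 17 C9 carbaldehyde
Product: 20 (E)-nitroalkene (C11=C12), via C11 nitro alcohol 18 (not isolated), via C11 nitro mesylate 19 (not isolated)
Conditions: MeNO2, KOtBu (10 mol %), THF/tBuOH, 0 °C; then MsCl, Et3N, CH2Cl2, 0 °C
Reagents that add atoms: nitromethane, C[N+](=O)[O-]
Why: Henry (nitroaldol) addition followed by mesylation and E1cB elimination should give the E nitroalkene; there is no γ-hydrogen, so the double bond cannot move out of conjugation.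

Step 14
Reactants: 20 (E)-nitroalkene; 21 sodium cyclopentadienide
Product: 24 cyclopent-4-ene-cis-1,3-diol (hydroxyls on C15 and C17 trans to the C11 substituent on C16; 11R), via 5-alkylcyclopentadiene 22 (not isolated), via anti endoperoxide 23 (not isolated)
Conditions: NaC5H5 (1.0 equiv), THF, −78 → −50 °C; AcOH, −78 °C; then O2, hν, tetraphenylporphyrin (cat.), CH2Cl2/MeOH, −78 °C; thiourea, −78 °C → rt
Reagents that add atoms: dioxygen, O=O
Why: Proposed new method: the cyclopentadienide carbon adds to C11 of the nitroalkene (Michael addition) to give the nitronate of the kinetic 5-substituted cyclopentadiene, whose 1,5-hydrogen shift is slow below about −20 °C. Singlet oxygen then adds across the diene termini C15 and C17 anti to the C16 substituent, and thiourea reduces the O–O bond with retention, so both hydroxyls end trans to C11. The closest known reactions are the low-temperature C-alkylation of NaC5H5 to 5-alkylcyclopentadienes that are trapped before they isomerise, Michael additions of carbon acids of similar acidity to nitroalkenes, and the photooxygenation and thiourea reduction of cyclopentadiene to cis-cyclopent-2-ene-1,4-diol. C11 is set by addition anti to the C10 branch of C9 with the tied-back ring carbon C8 next to the nitrovinyl carbon (Felkin-type control), which leads to the 11R configuration.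

Step 15
Reactants: 24 cyclopent-4-ene-cis-1,3-diol
Product: 25 bis(tert-butyldimethylsilyl) ether
Conditions: TBSOTf, 2,6-lutidine, CH2Cl2, −78 → 0 °C
Reagents that add atoms: tert-butyldimethylsilyl trifluoromethanesulfonate, CC(C)(C)[Si](C)(C)OS(=O)(=O)C(F)(F)F
Why: Silyl ether formation protects both carbinols for the oxidative steps; any silyl nitronate formed reverts to the nitro compound on work-up.

Step 16
Reactants: 25 bis(tert-butyldimethylsilyl) ether
Product: 28 bis(silyloxy) diacid (C14 and C19 carboxylic acids), via bicyclic ozonide 26 (not isolated), via bis(silyloxy) dialdehyde 27 (not isolated)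
Conditions: O3, CH2Cl2, −78 °C; PPh3; then NaClO2, NaH2PO4, 2-methylbut-2-ene, tBuOH/H2O, 0 °C → rt
Reagents that add atoms: ozone, [O-][O+]=O; sodium chlorite, [Na+].[O-]Cl=O
Why: Ozonolysis of the ring alkene and Pinnick oxidation convert C14 and C19 into carboxyl groups; the neutral primary nitro group and the ketal are inert, and the buffered oxidation does not epimerise the α-silyloxy centers.

Step 17
Reactants: 28 bis(silyloxy) diacid
Product: 29 dimethyl ester
Conditions: TMSCHN2, PhMe/MeOH, 0 °C
Reagents that add atoms: (trimethylsilyl)diazomethane, C[Si](C)(C)C=[N+]=[N-]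
Why: Esterification with a diazoalkane under neutral conditions gives both methyl esters without touching the silyl ethers or the nitro group.

Step 18
Reactants: 29 dimethyl ester
Product: 30 C12 aldehyde
Conditions: KOtBu (1.05 equiv), THF, −78 °C; then O3, CH2Cl2/MeOH, −78 °C; Me2S
Reagents that add atoms: ozone, [O-][O+]=O
Why: Nef reaction by ozonolysis of the nitronate: only the nitro-bearing carbon is deprotonated at −78 °C, and cleavage of the C=N bond gives the aldehyde without acid, so the ketal and the silyl ethers survive. The hindered C11 center should not enolise at this temperature.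

Step 19
Reactants: 30 C12 aldehyde
Product: 32 hydroxy lactone (2,7-dioxabicyclo[3.2.1]octan-3-one with free C15 hydroxyl), via dihydroxy aldehyde diester 31 (not isolated)
Conditions: HF·pyridine, THF, 0 °C → rt; then CSA (20 mol %), PhMe, 4 Å MS, 60 °C
Reagents that add atoms: none
Why: After desilylation the aldehyde forms five-membered lactols with either hydroxyl reversibly, and the lactol whose oxygen is cis to the other arm lactonises with loss of methanol (acetalisation and transesterification under thermodynamic control). C11 selects the arm: closure through O18–C17 places the hydroazulenyl group over the lactone bridge next to H15, whereas the other mode would press it against the exo ester. C12 is fixed by the bicycle, and the anhydrous acid leaves the dioxolane in place.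

Step 20
Reactants: 32 hydroxy lactone
Product: 33 C15 acetate
Conditions: Ac2O, pyridine, DMAP (cat.), CH2Cl2, 0 °C → rt
Reagents that add atoms: acetic anhydride, CC(=O)OC(C)=O
Why: Acylation of the equatorial secondary hydroxyl.

Step 21
Reactants: 33 C15 acetate
Product: 34 C1 ketone
Conditions: PPTS, acetone/H2O, 50 °C
Reagents that add atoms: water, O
Why: Acid-catalysed acetal hydrolysis; the acylal is the stable closed form under these conditions. The cis ring fusion should hold, because epimerisation at C10 would place C1 on the face of the C9 bicycle.

Step 22
Reactants: 34 C1 ketone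
Product: 35 target compound
Conditions: Zn, CH2Br2, TiCl4, THF/CH2Cl2, 0 °C → rt
Reagents that add atoms: dibromomethane, BrCBr
Why: Takai–Lombardo methylenation: the non-basic titanium–zinc methylene reagent reacts with hindered, enolisable ketones and leaves esters, the lactone and the acetate alone, so C10 is not epimerised.

## Compound list

1 | 3-methylcyclohex-2-en-1-one | CC1=CC(=O)CCC1 | starting material
2 | 3,3-dimethyl-1-(trimethylsilyloxy)cyclohex-1-ene | CC1(C)CCCC(O[Si](C)(C)C)=C1 | intermediate
3 | 5,5-dimethyl-1-(trimethylsilyloxy)bicyclo[4.1.0]heptane (racemic, cis-fused) | C[Si](C)(C)OC12CCCC(C)(C)C1C2 | intermediate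
4 | 3-chloro-4,4-dimethylcycloheptan-1-one (racemic; not isolated) | O=C1CC(Cl)C(C)(C)CCC1 | intermediate
5 | 4,4-dimethylcyclohept-2-en-1-one | O=C1C=CC(C)(C)CCC1 | intermediate
6 | (E)-pent-3-en-2-one | C/C=C/C(C)=O | starting material
7 | (E)-2-(tert-butyldimethylsilyloxy)penta-1,3-diene | C=C(O[Si](C)(C)C(C)(C)C)/C=C/C | intermediate
8 | Diels–Alder adduct: cis-fused cycloheptanone–cyclohexene, C1 ketone, C8 tert-butyldimethylsilyl enol ether (C8=C11), C9 methyl; H6, H9 and H10 on one face, C6 and C10 arranged as in the target | O=C1CCCC(C)(C)[C@@H]2CC(O[Si](C)(C)C(C)(C)C)=C[C@H](C)[C@H]12 | intermediate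
9 | cis-fused enedione: C1 ketone, C8 ketone conjugated with C11=C9 (C9 methyl); H6 and H10 cis | O=C1CCCC(C)(C)[C@@H]2CC(=O)C=C(C)[C@H]12 | intermediate
10 | enone ketal: C1 ethylene ketal of 9 | O1CCOC12CCCC(C)(C)[C@@H]3CC(=O)C=C(C)[C@H]23 | intermediate
11 | epoxy ketone: C9–C11 epoxide of 10 on the face of H6 and H10, oxygen anti to C1 | O1CCOC12CCCC(C)(C)[C@@H]3CC(=O)[C@H]4O[C@@]4(C)[C@H]23 | intermediate
12 | hydroazulenone carbaldehyde: cis-fused C8 cyclopentanone, quaternary C9 with methyl (syn to C1) and formyl C11 (syn to H6 and H10), C1 ethylene ketal | O1CCOC12CCCC(C)(C)[C@@H]3CC(=O)[C@@](C)(C=O)[C@H]23 | intermediate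
13 | C9 vinyl ketone (C11=CH2 in place of the formyl group of 12) | O1CCOC12CCCC(C)(C)[C@@H]3CC(=O)[C@@](C)(C=C)[C@H]23 | intermediate
14 | C8 hydrazone of 13 (not isolated) | O1CCOC12CCCC(C)(C)[C@@H]3CC(=NN)[C@@](C)(C=C)[C@H]23 | intermediate
15 | C9 vinyl hydroazulene ketal (C8 methylene) | O1CCOC12CCCC(C)(C)[C@@H]3CC[C@@](C)(C=C)[C@H]23 | intermediate
16 | secondary ozonide (1,2,4-trioxolane) of 15 (not isolated) | O1CCOC12CCCC(C)(C)[C@@H]3CC[C@@](C)(C4OCOO4)[C@H]23 | intermediate
17 | C9 carbaldehyde (C11 formyl, C8 methylene, C1 ketal) | O1CCOC12CCCC(C)(C)[C@@H]3CC[C@@](C)(C=O)[C@H]23 | intermediate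
18 | β-nitro alcohol: C11 carbinol, C12 nitromethyl, both C11 epimers (not isolated) | O1CCOC12CCCC(C)(C)[C@@H]3CC[C@@](C)(C(O)C[N+](=O)[O-])[C@H]23 | intermediate
19 | methanesulfonate of 18 (not isolated) | O1CCOC12CCCC(C)(C)[C@@H]3CC[C@@](C)(C(OS(C)(=O)=O)C[N+](=O)[O-])[C@H]23 | intermediate
20 | (E)-nitroalkene, C9–C11H=C12H–NO2 | O1CCOC12CCCC(C)(C)[C@@H]3CC[C@@](C)(/C=C/[N+](=O)[O-])[C@H]23 | intermediate
21 | sodium cyclopentadienide | [Na+].[cH-]1cccc1 | starting material
22 | 5-substituted cyclopenta-1,3-diene: ring sp3 carbon C16 bonded to C11 (11R), C12 nitromethyl (not isolated) | O1CCOC12CCCC(C)(C)[C@@H]3CC[C@@](C)([C@H](C[N+](=O)[O-])C4C=CC=C4)[C@H]23 | intermediate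
23 | endoperoxide: 2,3-dioxabicyclo[2.2.1]hept-5-ene with C16 as the one-carbon bridge and the peroxide bridge anti to the C11 substituent (not isolated) | O1CCOC12CCCC(C)(C)[C@@H]3CC[C@@](C)([C@H](C[N+](=O)[O-])[C@H]4[C@H]5C=C[C@@H]4OO5)[C@H]23 | intermediate
24 | cyclopent-4-ene-cis-1,3-diol: hydroxyls on C15 and C17 cis to each other and trans to the C11 substituent on C16; 11R | O1CCOC12CCCC(C)(C)[C@@H]3CC[C@@](C)([C@H](C[N+](=O)[O-])[C@H]4[C@H](O)C=C[C@@H]4O)[C@H]23 | intermediate
25 | bis(tert-butyldimethylsilyl) ether of 24 | O1CCOC12CCCC(C)(C)[C@@H]3CC[C@@](C)([C@H](C[N+](=O)[O-])[C@H]4[C@H](O[Si](C)(C)C(C)(C)C)C=C[C@@H]4O[Si](C)(C)C(C)(C)C)[C@H]23 | intermediate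
26 | bicyclic ozonide of 25 (not isolated) | O1CCOC12CCCC(C)(C)[C@@H]3CC[C@@](C)([C@H](C[N+](=O)[O-])[C@H]4[C@H](O[Si](C)(C)C(C)(C)C)C5OC(OO5)[C@@H]4O[Si](C)(C)C(C)(C)C)[C@H]23 | intermediate
27 | bis(silyloxy) dialdehyde: C14 and C19 formyl groups (not isolated) | O1CCOC12CCCC(C)(C)[C@@H]3CC[C@@](C)([C@H](C[N+](=O)[O-])[C@@H]([C@H](O[Si](C)(C)C(C)(C)C)C=O)[C@@H](O[Si](C)(C)C(C)(C)C)C=O)[C@H]23 | intermediate
28 | bis(silyloxy) diacid: 2,4-bis(silyloxy)glutaric acid carrying the C11 nitroalkyl group on C16 | O1CCOC12CCCC(C)(C)[C@@H]3CC[C@@](C)([C@H](C[N+](=O)[O-])[C@@H]([C@H](O[Si](C)(C)C(C)(C)C)C(=O)O)[C@@H](O[Si](C)(C)C(C)(C)C)C(=O)O)[C@H]23 | intermediate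
29 | dimethyl ester of 28 | O1CCOC12CCCC(C)(C)[C@@H]3CC[C@@](C)([C@H](C[N+](=O)[O-])[C@@H]([C@H](O[Si](C)(C)C(C)(C)C)C(=O)OC)[C@@H](O[Si](C)(C)C(C)(C)C)C(=O)OC)[C@H]23 | intermediate
30 | C12 aldehyde (nitromethyl of 29 converted into formyl) | O1CCOC12CCCC(C)(C)[C@@H]3CC[C@@](C)([C@H](C=O)[C@@H]([C@H](O[Si](C)(C)C(C)(C)C)C(=O)OC)[C@@H](O[Si](C)(C)C(C)(C)C)C(=O)OC)[C@H]23 | intermediate
31 | dihydroxy aldehyde diester (open chain or lactol; not isolated) | O1CCOC12CCCC(C)(C)[C@@H]3CC[C@@](C)([C@H](C=O)[C@@H]([C@H](O)C(=O)OC)[C@@H](O)C(=O)OC)[C@H]23 | intermediate
32 | hydroxy lactone: 2,7-dioxabicyclo[3.2.1]octan-3-one with free C15 hydroxyl, C17 methyl ester, C1 ketal | O1CCOC12CCCC(C)(C)[C@@H]3CC[C@@](C)([C@@H]4[C@@H]5OC(=O)[C@@H](O)[C@H]4[C@H](C(=O)OC)O5)[C@H]23 | intermediate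
33 | C15 acetate of 32 | O1CCOC12CCCC(C)(C)[C@@H]3CC[C@@](C)([C@@H]4[C@@H]5OC(=O)[C@@H](OC(C)=O)[C@H]4[C@H](C(=O)OC)O5)[C@H]23 | intermediate
34 | C1 ketone | O=C1CCCC(C)(C)[C@@H]2CC[C@@](C)([C@@H]3[C@@H]4OC(=O)[C@@H](OC(C)=O)[C@H]3[C@H](C(=O)OC)O4)[C@H]12 | intermediate
35 | CNP0215240.1 | C=C1CCCC(C)(C)[C@@H]2CC[C@@](C)([C@@H]3[C@@H]4OC(=O)[C@@H](OC(C)=O)[C@H]3[C@H](C(=O)OC)O4)[C@H]12 | target

## Step count and least certain steps

Total: 22 steps. Longest linear sequence: 21 steps (1 to 35; step 4 makes the diene branch).

Step 14 (proposed new method). The ring double bonds may move before the photooxygenation, by proton exchange between the adduct and unreacted cyclopentadienide or by a 1,5-hydrogen shift on warming; this would place the substituent on a diene carbon. The facial selectivity at C11 may also be poor, because it rests on the small difference between the methyl group and the ring methylene on C9. The fallback uses known chemistry, sets out from 20 and returns at 24. A bifunctional thiourea–tertiary amine catalyst (Takemoto type, the enantiomer that directs the donor to the Re face of C11) adds cyclopent-4-ene-1,3-dione to 20 and gives the 2-substituted cyclopent-4-ene-1,3-dione F1 with catalyst control at C11. NaBH4 with CeCl3·7H2O at −78 °C reduces both carbonyls from the face away from the C11 substituent to the all-cis diol F2. Double Mitsunobu inversion (4-nitrobenzoic acid, PPh3, DIAD) gives the trans,trans bis(4-nitrobenzoate) F3, and K2CO3 in MeOH releases 24.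

Step 9 (key step). A 1,2-hydride shift may compete with acyl migration, the Lewis acid may open the dioxolane, and the product may lose its formyl group during work-up. The fallback sets out from 10 and returns at 12. Dihydroxylation on the convex face (OsO4, N-methylmorpholine N-oxide) gives the keto diol F4, and pinacol rearrangement with a catalytic protic acid (TsOH, benzene) ionises the tertiary C9 carbinol; the same acyl shift follows without the epoxide and without a stoichiometric Lewis acid near the ketal.

Step 5. The cycloaddition may be slow, because the β-carbon of 5 is next to the gem-dimethyl carbon; the catalyst may then desilylate the diene or give incomplete face selectivity. The fallback sets out from 5 and 7 and returns at 10. EtAlCl2-promoted cycloaddition gives the racemic adduct, that is 8 together with its enantiomer F5. Steps 6 and 7 applied to the racemate give 9 with its enantiomer F6 and then 10 with its enantiomer F7, and preparative chromatography on a chiral stationary phase separates 10 from F7.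

Step 19. Lactonisation of a hydroxyl of one arm onto the ester of the other (five-membered ring) may compete with the bicyclic closure, the wrong arm may close, or C11 may epimerise through the enol of the aldehyde. The fallback sets out from 28 and returns at 32. The Nef reaction is run on the diacid (KOtBu, 3.1 equiv, then O3) to give the aldehyde diacid F8. HF·pyridine then removes the silyl groups, and the free acid closes onto the lactol as an acylal without having to expel methanol, giving the hydroxy lactone acid F9; TMSCHN2 methylates the remaining acid to 32.

Step 22. Conversion may be low at the hindered ketone, and the Lewis-acidic reagent may open the acylal or epimerise C10 through the titanium enolate. The fallback sets out from 34 and returns at 35. Addition of Me3SiCH2Li in the presence of CeCl3 at −78 °C gives the β-hydroxysilane F10, and acid-mediated Peterson elimination (HF·pyridine) gives 35.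

## Further compounds

F1 | step 14 | 2-substituted cyclopent-4-ene-1,3-dione (C16 between the two carbonyls, 11R) | O1CCOC12CCCC(C)(C)[C@@H]3CC[C@@](C)([C@H](C[N+](=O)[O-])C4C(=O)C=CC4=O)[C@H]23
F2 | step 14 | all-cis cyclopent-4-ene-1,3-diol (hydroxyls cis to the C11 substituent) | O1CCOC12CCCC(C)(C)[C@@H]3CC[C@@](C)([C@H](C[N+](=O)[O-])[C@H]4[C@@H](O)C=C[C@H]4O)[C@H]23
F3 | step 14 | trans,trans bis(4-nitrobenzoate) of 24 | O1CCOC12CCCC(C)(C)[C@@H]3CC[C@@](C)([C@H](C[N+](=O)[O-])[C@H]4[C@H](OC(=O)c5ccc(cc5)[N+](=O)[O-])C=C[C@@H]4OC(=O)c5ccc(cc5)[N+](=O)[O-])[C@H]23
F4 | step 9 | keto diol: C9 and C11 hydroxyls cis, on the face of H6 and H10 | O1CCOC12CCCC(C)(C)[C@@H]3CC(=O)[C@@H](O)[C@](O)(C)[C@H]23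
F5 | step 5 | enantiomer of 8 | O=C1CCCC(C)(C)[C@H]2CC(O[Si](C)(C)C(C)(C)C)=C[C@@H](C)[C@@H]12
F6 | step 5 | enantiomer of 9 | O=C1CCCC(C)(C)[C@H]2CC(=O)C=C(C)[C@@H]12
F7 | step 5 | enantiomer of 10 | O1CCOC12CCCC(C)(C)[C@H]3CC(=O)C=C(C)[C@@H]23
F8 | step 19 | aldehyde diacid (bis-silyl ether) | O1CCOC12CCCC(C)(C)[C@@H]3CC[C@@](C)([C@H](C=O)[C@@H]([C@H](O[Si](C)(C)C(C)(C)C)C(=O)O)[C@@H](O[Si](C)(C)C(C)(C)C)C(=O)O)[C@H]23
F9 | step 19 | hydroxy lactone acid (C17 carboxylic acid) | O1CCOC12CCCC(C)(C)[C@@H]3CC[C@@](C)([C@@H]4[C@@H]5OC(=O)[C@@H](O)[C@H]4[C@H](C(=O)O)O5)[C@H]23
F10 | step 22 | β-hydroxysilane: C1 carbinol with trimethylsilylmethyl group, both C1 epimers | C[Si](C)(C)CC1(O)CCCC(C)(C)[C@@H]2CC[C@@](C)([C@@H]3[C@@H]4OC(=O)[C@@H](OC(C)=O)[C@H]3[C@H](C(=O)OC)O4)[C@H]12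
A1 | alternative 1 | methyl 2-diazo-4-methylpent-3-enoate | COC(=O)C(=[N+]=[N-])C=C(C)C
A2 | alternative 1 | 1-(1-ethoxyvinyl)-5-methyl-5-[2-(triisopropylsilyloxy)ethyl]cyclopent-1-ene, quaternary carbon configured as C9 of the target | C=C(OCC)C1=CCC[C@@]1(C)CCO[Si](C(C)C)(C(C)C)C(C)C
A3 | alternative 1 | bicyclic cycloheptadiene ester | COC(=O)C1=CC(C)(C)[C@@H]2CC[C@@](C)(CCO[Si](C(C)C)(C(C)C)C(C)C)C2=C(OCC)C1
A4 | alternative 2 | open-chain dihydroxyglutarate aldehyde | O1CCOC12CCCC(C)(C)[C@@H]3CC[C@@](C)([C@H](C=O)[C@@H]([C@H](O)C(=O)OC)[C@@H](O)C(=O)OC)[C@H]23
A5 | alternative 2 | bicyclic hydroxy lactone ester | O1CCOC12CCCC(C)(C)[C@@H]3CC[C@@](C)([C@@H]4[C@@H]5OC(=O)[C@@H](O)[C@H]4[C@H](C(=O)OC)O5)[C@H]23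
A6 | alternative 3 | unsaturated lactone whose C12 acetal oxygen carries the aminoxyl-substituted glycolate (both C17 epimers) | C=C1CCCC(C)(C)[C@@H]2CC[C@@](C)([C@H]3C=CC(=O)O[C@@H]3OC(ON4C(C)(C)CCCC4(C)C)C(=O)OC)[C@H]12
A7 | alternative 3 | bicyclic lactone with aminoxyl on C15 | C=C1CCCC(C)(C)[C@@H]2CC[C@@](C)([C@@H]3[C@@H]4OC(=O)[C@@H](ON5C(C)(C)CCCC5(C)C)[C@H]3[C@H](C(=O)OC)O4)[C@H]12
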